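**Strategy.** The route rests on cutting the Q–C4 bond, the crowded link between ring D and the alkene carbon C4 of ring A. A dianionic Carroll rearrangement makes this bond and the isolated quaternary stereocentre Q in one [3,3] shift. It uses the fact that the carbinol carbon of ring D stands 1,3 to its methyl-bearing alkene carbon, so the C–O stereocentre is converted into Q and C4 is delivered as the CH2 group flanking the C3 carbonyl. The precursor is the acetoacetate of (S)-3,5,5-trimethylcyclohex-2-en-1-ol. Ring A is then annulated at C2 and C4, ring B is closed last as a C7=C10 enoate, and C10–O and lactone ring C follow.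

Key step: step 3

Remarks before the steps:
- Locants: C1 carries the oxymethylene C12; C2 and C3 are the ring A methylenes; C4=C5 is the ring A alkene and C4 bears Q; C6 is the ring B methylene; C7–C8(=O)–O9–C10 is lactone ring C; C11 is the sp3 fusion carbon; Q is the quaternary carbon of ring D.
- Configuration: a same-face 1,3-shift turns the (S)-carbinol of 5 into (S)-Q, which is the configuration of the target, so 5 and 8 are used as drawn.
- Assumption for step 1: the alkenyl arm of isophorone takes the large-group site of the oxazaborolidine complex, so the (R)-catalyst gives (S)-2.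
- Assumption for step 6: the quinidine-derived primary amine gives the 1S adduct; if the sense is the opposite, the quinine-derived pseudo-enantiomer, (8α,9S)-6′-methoxycinchonan-9-amine, is used with no other change.
- Design choice: ring B is closed by olefination and not brought in as a cyclopentanone. Late desaturation of a C7 ester would have to choose between the allylic C6–H and C10–H, and a 3-substituted cyclopentanone has two competing α-carbons.

Step 1
Reactants: 1 isophorone
Product: 2 (S)-3,5,5-trimethylcyclohex-2-en-1-ol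
Conditions: (R)-1-methyl-3,3-diphenyltetrahydro-1H,3H-pyrrolo[1,2-c][1,3,2]oxazaborole (10 mol %), BH3·SMe2, THF, −20 °C; MeOH, aqueous work-up
Reagents that add atoms: none
Why: Corey–Bakshi–Shibata reduction, in which the oxazaborolidine–borane complex delivers hydride to one carbonyl face only, should set the (S)-carbinol centre whose enantiomeric purity is later carried into Q.

Step 2
Reactants: 2 (S)-3,5,5-trimethylcyclohex-2-en-1-ol; 3 2,2,6-trimethyl-4H-1,3-dioxin-4-one
Product: 5 (S)-3,5,5-trimethylcyclohex-2-en-1-yl 3-oxobutanoate, via acetylketene 4 (not isolated)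
Conditions: xylene, 135 °C, acetone distilled off
Reagents that add atoms: none
Why: Thermal retro-[4+2] cleavage of the dioxinone releases acetylketene, which acylates the secondary allylic alcohol under neutral conditions (acetoacetylation by acylketene trapping) without touching the carbinol configuration.

Step 3
Reactants: 5 (S)-3,5,5-trimethylcyclohex-2-en-1-yl 3-oxobutanoate
Product: 8 (S)-1-(1,5,5-trimethylcyclohex-2-en-1-yl)propan-2-one, via dilithium dienolate 6 (not isolated), via beta-keto acid 7 (not isolated)
Conditions: LiN(iPr)2 (2.2 equiv), THF, −78 °C, then 65 °C; 1 M HCl; toluene, 90 °C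
Reagents that add atoms: none
Why: Two equivalents of LiN(iPr)2 convert the acetoacetate into its dienolate, in which the ester-enolate carbon (the future C4) and the methyl-bearing alkene carbon of ring D are the ends of a six-atom array, so a concerted [3,3] shift forms the Q–C4 bond and moves the alkene to the former carbinol carbon; the resulting beta-keto carboxylate is protonated and decarboxylates on gentle heating. The closest known reaction is the dianionic Carroll rearrangement (an ester-enolate Claisen rearrangement) of cyclohex-2-enyl acetoacetates, including cases that build quaternary carbons. The step closes no ring and makes one skeletal bond. Q is the only new stereocentre and is controlled by the carbinol stereocentre of 5, because the tethered enolate can reach the alkene only on the side of the ring from which the ester oxygen departs, so the (S)-C–O centre becomes the (S)-C–C centre. The step needs full relay of the carbinol configuration across the allyl unit and C–C bonding at the fully substituted end of the alkene, in preference to proton transfer or expulsion of the allylic oxygen. Both follow from the geometry of the cyclic array, which can reach no other carbon and no other face, and the anionic variant runs in refluxing THF, well below the temperature at which a neutral allyl acetoacetate would eliminate, although the syn-axial methyl group of ring D is expected to slow the shift.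

Step 4
Reactants: 8 (S)-1-(1,5,5-trimethylcyclohex-2-en-1-yl)propan-2-one
Product: 9 (S)-1-(1,3,3-trimethylcyclohexyl)propan-2-one
Conditions: H2 (1 atm), Pd/C, EtOAc, 20 °C
Reagents that add atoms: none
Why: Heterogeneous catalytic hydrogenation saturates the cis-disubstituted ring D alkene and leaves the ketone and the quaternary centre untouched.

Step 5
Reactants: 9 (S)-1-(1,3,3-trimethylcyclohexyl)propan-2-one; 10 2-[(tert-butyldiphenylsilyl)oxy]acetaldehyde
Product: 13 (E)-5-[(tert-butyldiphenylsilyl)oxy]-1-[(1S)-1,3,3-trimethylcyclohexyl]pent-3-en-2-one, via lithium aldolate 11 (not isolated), via aldol mesylate 12 (not isolated)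
Conditions: LiN(SiMe3)2, THF, −78 °C; 10; then MsCl, NEt3, −78 → 20 °C
Reagents that add atoms: none
Why: Kinetic deprotonation occurs at the methyl group (the C4 methylene is neopentyl-like), the lithium enolate adds to the aldehyde (directed aldol addition), and the mesylated aldolate undergoes E1cB elimination to the conjugated (E)-enone that provides C2, C1 and C12.

Step 6
Reactants: 13 (E)-5-[(tert-butyldiphenylsilyl)oxy]-1-[(1S)-1,3,3-trimethylcyclohexyl]pent-3-en-2-one; 14 diethyl 2-oxobutanedioate
Product: 17 diethyl (1R,6S)-6-{[(tert-butyldiphenylsilyl)oxy]methyl}-4-oxo-3-[(1S)-1,3,3-trimethylcyclohexyl]cyclohex-2-ene-1,2-dicarboxylate, via Michael adduct 15 (not isolated), via ring ketol 16 (not isolated)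
Conditions: (9R)-6′-methoxycinchonan-9-amine (20 mol %), CF3CO2H (40 mol %), toluene, 25 °C; then TsOH·H2O (20 mol %), 110 °C, Dean–Stark
Reagents that add atoms: none
Why: Amine-catalysed asymmetric Michael addition (iminium activation of the enone) of the doubly activated CH2 of the oxalacetate sets C1, and the acid-catalysed intramolecular aldol condensation (Robinson-type annulation) can only join C4 to the alpha-keto ester carbonyl C5, which has no enolisable carbon on its other side, so ring A closes with the C4=C5 alkene while the acidic C11–H equilibrates to the arrangement trans to C1–H.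

Step 7
Reactants: 17 cyclohexenone diester
Product: 18 the C3 spiro-1,3-dithiolane of 17
Conditions: HS(CH2)2SH (3 equiv), BF3·OEt2 (20 mol %), CH2Cl2, 0 → 20 °C
Reagents that add atoms: ethane-1,2-dithiol, SCCS
Why: Lewis acid-catalysed dithioketalisation of the ketone, during which the tetrasubstituted alkene stays conjugated with the C6 ester and so has no reason to migrate.

Step 8
Reactants: 18 C3 dithiolane
Product: 19 diethyl (1R,6S)-6-{[(tert-butyldiphenylsilyl)oxy]methyl}-3-[(1S)-1,3,3-trimethylcyclohexyl]cyclohex-2-ene-1,2-dicarboxylate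
Conditions: Raney Ni (W-2, pre-refluxed in acetone), EtOH, 60 °C
Reagents that add atoms: none
Why: Raney nickel desulfurisation (Mozingo reduction) replaces both C–S bonds by C–H and removes the C3 oxygen, and the hindered tetrasubstituted enoate alkene is not expected to be hydrogenated on the deactivated metal.

Step 9
Reactants: 19 deoxy diester
Product: 20 [(1R,6S)-6-{[(tert-butyldiphenylsilyl)oxy]methyl}-3-[(1S)-1,3,3-trimethylcyclohexyl]cyclohex-2-ene-1,2-diyl]dimethanol
Conditions: iBu2AlH (5 equiv), CH2Cl2, −78 → 0 °C; aqueous Rochelle salt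
Reagents that add atoms: none
Why: 1,2-Reduction of both esters by the aluminium hydride gives the allylic C6 alcohol and the saturated C10 alcohol, the silyl ether being inert.

Step 10
Reactants: 20 diol
Product: 21 {(1R,6S)-2-(chloromethyl)-6-{[(tert-butyldiphenylsilyl)oxy]methyl}-3-[(1S)-1,3,3-trimethylcyclohexyl]cyclohex-2-en-1-yl}methanol
Conditions: N-chlorosuccinimide, Me2S, CH2Cl2, −20 → 0 °C
Reagents that add atoms: N-chlorosuccinimide, O=C1CCC(=O)N1Cl
Why: Corey–Kim chlorination, in which both hydroxyls are activated reversibly as alkoxysulfonium salts but only the allylic one is displaced by chloride, so the C6 chloride forms beside the free C10 alcohol.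

Step 11
Reactants: 21 allylic chloride
Product: 22 the stabilised ylide methyl 3-(ring A C5)-2-(triphenylphosphoranylidene)propanoate, with the C10 alcohol free
Conditions: Ph3P=CHCO2Me (2.2 equiv), NaI (10 mol %), toluene, 70 °C
Reagents that add atoms: methyl (triphenylphosphoranylidene)acetate, COC(=O)C=P(c1ccccc1)(c1ccccc1)c1ccccc1
Why: C-alkylation of the stabilised phosphorus ylide at the primary allylic chloride followed by transylidation (the second equivalent of ylide acts as the base) gives the substituted neutral ylide without touching the free hydroxyl.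

Step 12
Reactants: 22 hydroxy ylide
Product: 24 bicyclic enoate (C7(CO2Me)=C10, C4=C5, C1–H and C11–H trans, C12–OSi(tBu)Ph2), via aldehyde ylide 23 (not isolated)
Conditions: Dess–Martin periodinane, CH2Cl2, 0 → 40 °C
Reagents that add atoms: none
Why: Dess–Martin oxidation liberates the C10 aldehyde, which undergoes intramolecular Wittig olefination under neutral conditions to close the five-membered ring B, so the alkene lies between C7 and C10 by construction and the epimerisable beta,gamma-unsaturated aldehyde never meets base.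

Step 13
Reactants: 24 bicyclic enoate
Product: 26 methyl cis-beta-hydroxy ester (1S,7R,10S,11R in target locants), via pinacol boronate 25 (not isolated)
Conditions: CuCl (5 mol %), NaOtBu (10 mol %), 4,5-bis(diphenylphosphino)-9,9-dimethylxanthene (5 mol %), B2pin2, MeOH, THF, 20 °C; then NaBO3·4H2O, THF/H2O
Reagents that add atoms: sodium perborate, [Na+].[O-]OB=O
Why: Copper-catalysed conjugate borylation (borylcopper addition to the enoate, then protonation by methanol) should place boron on C10 from the face opposite the C1 arm on C11 and protonate C7 opposite the new boryl group, and the perborate oxidation replaces boron by hydroxyl with retention, giving the cis hydroxy ester with C10–O syn to C11–H.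

Step 14
Reactants: 26 hydroxy ester
Product: 27 cis-beta-hydroxy acid
Conditions: LiOH·H2O, THF/H2O, 0 °C; then 1 M HCl to pH 3
Reagents that add atoms: lithium hydroxide, [Li+].[OH-]
Why: Saponification of the methyl ester at low temperature, where carboxylate formation is faster than enolisation at C7 or retro-aldol cleavage.

Step 15
Reactants: 27 hydroxy acid
Product: 28 tricyclic beta-lactone, C12 tert-butyldiphenylsilyl ether
Conditions: TsCl, pyridine, 0 °C
Reagents that add atoms: none
Why: Beta-lactonisation by carboxyl activation (mixed carboxylic–sulfonic anhydride in pyridine), attacked by the cis hydroxyl with retention at C7 and C10.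

Step 16
Reactants: 28 silyl lactone
Product: 29 C12 primary alcohol of the tricyclic lactone
Conditions: HF·pyridine, THF, 0 → 20 °C
Reagents that add atoms: none
Why: Fluoride-mediated silyl ether cleavage under weakly acidic conditions that a beta-lactone tolerates.

Step 17
Reactants: 29 hydroxy lactone
Product: 30 target
Conditions: butanoyl chloride, pyridine, 4-(dimethylamino)pyridine (cat.), CH2Cl2, 0 °C
Reagents that add atoms: butanoyl chloride, CCCC(=O)Cl
Why: Acylation of the primary alcohol with the acid chloride under nucleophilic catalysis, conditions under which the beta-lactone is not opened.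

**Compound list**

1 | isophorone | CC1=CC(=O)CC(C)(C)C1 | starting material
2 | (S)-3,5,5-trimethylcyclohex-2-en-1-ol | O[C@@H]1C=C(C)CC(C)(C)C1 | intermediate
3 | 2,2,6-trimethyl-4H-1,3-dioxin-4-one | CC1=CC(=O)OC(C)(C)O1 | starting material
4 | acetylketene | CC(=O)C=C=O | intermediate
5 | (S)-3,5,5-trimethylcyclohex-2-en-1-yl 3-oxobutanoate | CC(=O)CC(=O)O[C@@H]1C=C(C)CC(C)(C)C1 | intermediate
6 | dilithium dienolate of 5 | [Li+].[Li+].C=C([O-])C=C([O-])O[C@@H]1C=C(C)CC(C)(C)C1 | intermediate
7 | 3-oxo-2-(1,5,5-trimethylcyclohex-2-en-1-yl)butanoic acid (Q as in 8, both C4 epimers) | CC(=O)C(C(=O)O)[C@@]1(C)C=CCC(C)(C)C1 | intermediate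
8 | (S)-1-(1,5,5-trimethylcyclohex-2-en-1-yl)propan-2-one | CC(=O)C[C@@]1(C)C=CCC(C)(C)C1 | intermediate
9 | (S)-1-(1,3,3-trimethylcyclohexyl)propan-2-one | CC(=O)C[C@@]1(C)CCCC(C)(C)C1 | intermediate
10 | 2-[(tert-butyldiphenylsilyl)oxy]acetaldehyde | O=CCO[Si](c1ccccc1)(c1ccccc1)C(C)(C)C | starting material
11 | lithium aldolate of 9 and 10 (carbinol epimers) | [Li+].[O-]C(CO[Si](c1ccccc1)(c1ccccc1)C(C)(C)C)CC(=O)C[C@@]1(C)CCCC(C)(C)C1 | intermediate
12 | methanesulfonate of the aldol | CS(=O)(=O)OC(CO[Si](c1ccccc1)(c1ccccc1)C(C)(C)C)CC(=O)C[C@@]1(C)CCCC(C)(C)C1 | intermediate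
13 | (E)-5-[(tert-butyldiphenylsilyl)oxy]-1-[(1S)-1,3,3-trimethylcyclohexyl]pent-3-en-2-one | CC(C)(C)[Si](c1ccccc1)(c1ccccc1)OC/C=C/C(=O)C[C@@]1(C)CCCC(C)(C)C1 | intermediate
14 | diethyl 2-oxobutanedioate | CCOC(=O)CC(=O)C(=O)OCC | starting material
15 | diethyl 2-{(2S)-1-[(tert-butyldiphenylsilyl)oxy]-4-oxo-5-[(1S)-1,3,3-trimethylcyclohexyl]pentan-2-yl}-3-oxobutanedioate (C11 epimers) | CCOC(=O)C(=O)C(C(=O)OCC)[C@@H](CO[Si](c1ccccc1)(c1ccccc1)C(C)(C)C)CC(=O)C[C@@]1(C)CCCC(C)(C)C1 | intermediate
16 | ring A ketol: diethyl 2-hydroxy-4-oxocyclohexane-1,2-dicarboxylate carrying Q at C4 and the silyloxymethyl group at C1 (C1 as in 15, other centres mixed) | CCOC(=O)C1(O)C(C(=O)OCC)[C@@H](CO[Si](c2ccccc2)(c2ccccc2)C(C)(C)C)CC(=O)C1[C@@]3(C)CCCC(C)(C)C3 | intermediate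
17 | diethyl (1R,6S)-6-{[(tert-butyldiphenylsilyl)oxy]methyl}-4-oxo-3-[(1S)-1,3,3-trimethylcyclohexyl]cyclohex-2-ene-1,2-dicarboxylate | CC(C)(C)[Si](c1ccccc1)(c1ccccc1)OC[C@H]1CC(=O)C([C@@]2(C)CCCC(C)(C)C2)=C(C(=O)OCC)[C@@H]1C(=O)OCC | intermediate
18 | C3 spiro-1,3-dithiolane of 17 | CC(C)(C)[Si](c1ccccc1)(c1ccccc1)OC[C@H]1CC3(SCCS3)C([C@@]2(C)CCCC(C)(C)C2)=C(C(=O)OCC)[C@@H]1C(=O)OCC | intermediate
19 | diethyl (1R,6S)-6-{[(tert-butyldiphenylsilyl)oxy]methyl}-3-[(1S)-1,3,3-trimethylcyclohexyl]cyclohex-2-ene-1,2-dicarboxylate | CC(C)(C)[Si](c1ccccc1)(c1ccccc1)OC[C@H]1CCC([C@@]2(C)CCCC(C)(C)C2)=C(C(=O)OCC)[C@@H]1C(=O)OCC | intermediate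
20 | [(1R,6S)-6-{[(tert-butyldiphenylsilyl)oxy]methyl}-3-[(1S)-1,3,3-trimethylcyclohexyl]cyclohex-2-ene-1,2-diyl]dimethanol | CC(C)(C)[Si](c1ccccc1)(c1ccccc1)OC[C@H]1CCC([C@@]2(C)CCCC(C)(C)C2)=C(CO)[C@@H]1CO | intermediate
21 | {(1R,6S)-2-(chloromethyl)-6-{[(tert-butyldiphenylsilyl)oxy]methyl}-3-[(1S)-1,3,3-trimethylcyclohexyl]cyclohex-2-en-1-yl}methanol | CC(C)(C)[Si](c1ccccc1)(c1ccccc1)OC[C@H]1CCC([C@@]2(C)CCCC(C)(C)C2)=C(CCl)[C@@H]1CO | intermediate
22 | methyl 2-(triphenylphosphoranylidene)propanoate attached through its C3 to C5 of ring A, C10 alcohol free | CC(C)(C)[Si](c1ccccc1)(c1ccccc1)OC[C@H]1CCC([C@@]2(C)CCCC(C)(C)C2)=C(CC(C(=O)OC)=P(c2ccccc2)(c2ccccc2)c2ccccc2)[C@@H]1CO | intermediate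
23 | C10 aldehyde of 22 | CC(C)(C)[Si](c1ccccc1)(c1ccccc1)OC[C@H]1CCC([C@@]2(C)CCCC(C)(C)C2)=C(CC(C(=O)OC)=P(c2ccccc2)(c2ccccc2)c2ccccc2)[C@@H]1C=O | intermediate
24 | bicyclic enoate: methyl ester on C7, C7=C10 and C4=C5 alkenes, C1–H and C11–H trans, silyl ether on C12 | CC(C)(C)[Si](c1ccccc1)(c1ccccc1)OC[C@H]1CCC([C@@]2(C)CCCC(C)(C)C2)=C2CC(C(=O)OC)=C[C@@H]21 | intermediate
25 | C10 pinacol boronate, boron cis to the C7 ester and syn to C11–H | CC(C)(C)[Si](c1ccccc1)(c1ccccc1)OC[C@H]1CCC([C@@]2(C)CCCC(C)(C)C2)=C2C[C@@H](C(=O)OC)[C@@H](B3OC(C)(C)C(C)(C)O3)[C@@H]21 | intermediate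
26 | methyl cis-beta-hydroxy ester (1S,7R,10S,11R) | CC(C)(C)[Si](c1ccccc1)(c1ccccc1)OC[C@H]1CCC([C@@]2(C)CCCC(C)(C)C2)=C2C[C@@H](C(=O)OC)[C@@H](O)[C@@H]21 | intermediate
27 | cis-beta-hydroxy acid (1S,7R,10S,11R) | CC(C)(C)[Si](c1ccccc1)(c1ccccc1)OC[C@H]1CCC([C@@]2(C)CCCC(C)(C)C2)=C2C[C@@H](C(=O)O)[C@@H](O)[C@@H]21 | intermediate
28 | tricyclic beta-lactone, C12 tert-butyldiphenylsilyl ether | CC(C)(C)[Si](c1ccccc1)(c1ccccc1)OC[C@H]1CCC([C@@]2(C)CCCC(C)(C)C2)=C2C[C@H]3C(=O)O[C@H]3[C@@H]21 | intermediate
29 | tricyclic beta-lactone, C12 alcohol | OC[C@H]1CCC([C@@]2(C)CCCC(C)(C)C2)=C2C[C@H]3C(=O)O[C@H]3[C@@H]21 | intermediate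
30 | target | CCCC(=O)OC[C@H]1CCC([C@@]2(C)CCCC(C)(C)C2)=C2C[C@H]3C(=O)O[C@H]3[C@@H]21 | target

**Count.** Total step count: 17. Longest linear sequence: 17 steps (1 to 30; every other input is purchased).

**Steps most likely to fail**

1. Step 3, the key step. The sigmatropic shift is slowed by the syn-axial methyl group of ring D, so proton transfer within the dianion and loss of the allylic oxygen by elimination may overtake it. The fallback sets out from 2 and comes back at 8. Heating 2 with 1,1-dimethoxy-N,N-dimethylethanamine in xylene at 140 °C should form the ketene N,O-acetal and, by an Eschenmoser–Claisen rearrangement with the same face-to-face 1,3-transfer, (S)-N,N-dimethyl-2-(1,5,5-trimethylcyclohex-2-en-1-yl)acetamide F1. MeLi in THF at −78 to 0 °C then converts this tertiary amide into ketone 8.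

2. Step 6. The iminium ion of an enone flanked by a neopentyl-type methylene may form slowly, so uncatalysed background addition would erode face selectivity at C1; the adduct may also cyclise through oxygen to a pyran before the slow carbon–carbon closure at C4. The fallback sets out from 9, 10 and 14 and comes back at 15. Knoevenagel condensation of 10 with 14 (piperidinium acetate, CH2Cl2, molecular sieves) gives diethyl 2-{2-[(tert-butyldiphenylsilyl)oxy]ethylidene}-3-oxobutanedioate F2. Ketone 9 is then added to F2 under enamine catalysis with (S)-1-(pyrrolidin-2-ylmethyl)pyrrolidine and CF3CO2H, where the amine condenses at the unhindered methyl terminus (C2) instead of at the enone, to reach adduct 15, which is cyclised as in step 6 to 17.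

3. Step 10. The neighbouring C10 hydroxyl may attack the activated allylic carbon and close a five-membered ether, and the second hydroxyl may be chlorinated as well. The fallback sets out from 20 and comes back at 24. Methyl chloroformate and pyridine give the bis(methyl carbonate) F3. Pd(PPh3)4 (zerovalent palladium) with trimethyl phosphonoacetate in THF at 50 °C ionises only the allylic carbonate (Tsuji–Trost allylic alkylation), and the released methoxide deprotonates the pronucleophile, giving the C6-alkylated phosphonate carbonate F4. K2CO3 in MeOH removes the remaining carbonate to give the hydroxy phosphonate F5. Dess–Martin oxidation to the aldehyde F6 and intramolecular Horner–Wadsworth–Emmons closure (LiCl, iPr2NEt, MeCN) return to 24.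

Further compounds
F1 | step 3 | (S)-N,N-dimethyl-2-(1,5,5-trimethylcyclohex-2-en-1-yl)acetamide | CN(C)C(=O)C[C@@]1(C)C=CCC(C)(C)C1
F2 | step 6 | diethyl 2-{2-[(tert-butyldiphenylsilyl)oxy]ethylidene}-3-oxobutanedioate | CCOC(=O)C(=O)C(=CCO[Si](c1ccccc1)(c1ccccc1)C(C)(C)C)C(=O)OCC
F3 | step 10 | bis(methyl carbonate) of diol 20 | CC(C)(C)[Si](c1ccccc1)(c1ccccc1)OC[C@H]1CCC([C@@]2(C)CCCC(C)(C)C2)=C(COC(=O)OC)[C@@H]1COC(=O)OC
F4 | step 10 | C6-alkylated trimethyl phosphonoacetate with the C10 methyl carbonate retained | CC(C)(C)[Si](c1ccccc1)(c1ccccc1)OC[C@H]1CCC([C@@]2(C)CCCC(C)(C)C2)=C(CC(C(=O)OC)P(=O)(OC)OC)[C@@H]1COC(=O)OC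
F5 | step 10 | hydroxy phosphonate (C10 alcohol free) | CC(C)(C)[Si](c1ccccc1)(c1ccccc1)OC[C@H]1CCC([C@@]2(C)CCCC(C)(C)C2)=C(CC(C(=O)OC)P(=O)(OC)OC)[C@@H]1CO
F6 | step 10 | C10 aldehyde of F5 | CC(C)(C)[Si](c1ccccc1)(c1ccccc1)OC[C@H]1CCC([C@@]2(C)CCCC(C)(C)C2)=C(CC(C(=O)OC)P(=O)(OC)OC)[C@@H]1C=O
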